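## The problem

4-O-Demethylplanaic acid (18) is a depside: two benzene rings joined only by an aryl ester between the carboxyl carbon of ring A and O-4 of ring B. Both rings are the same unit, a 2-methoxy-6-pentylbenzoyl group oxygenated at C4, so one building block can serve twice if its C4–OH and its carboxyl group can be masked independently. The molecule has no stereocentre, so nothing has to be controlled or relayed, and any stereocentre that appears on the way is temporary. The difficulties are regiochemical and functional. In each ring the C2 oxygen is methylated and the C4 oxygen is not, which is awkward on a resorcinol because the C4–OH is the more reactive of the two. The benzoyl carbon lies between two ortho substituents, which slows esterification and hydrolysis. The depside ester does not survive hydroxide or alkoxide, and electron-rich acids of this type can lose CO2 in hot acid, so the last operations must be neutral. The enabling feature is that C2–OMe and C4–OH of one ring are the enol ether and the ketone of a 3-methoxycyclohex-2-enone (C1 bearing the ester, C2=C3 the enol ether, C4 the carbonyl, C6 the pentyl group). Such a ring can be closed at the C3–C4 bond from an open chain in which the methyl ether is already in place, and dehydrogenation then gives the arene with the oxygen pattern fixed.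

## Retrosynthesis

**18 from 17.** The last cut removes two benzyl groups, the ether on O-4 of ring A and the ester on the ring B carboxyl. Hydrogenolysis is neutral and leaves the depside ester alone, which a methyl ester at this hindered position would not allow. The precursor 17 is the fully protected depside; the forward step only has to cleave two benzylic C–O bonds.

**17 from 15 and 13.** The acyl–oxygen bond of the depside ester is cut. Building ring A on a preformed ester is the neighbouring choice, but it would leave two free phenols in ring A. The cut gives acid 15 and phenol 13, which share one carbon skeleton, so the problem halves. The forward reaction must acylate a phenol with a di-ortho-substituted acid; the mixed trifluoroacetic anhydride 16 is the usual answer for depsides.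

**15 from 13 through 14.** Acid 15 is phenol 13 with O-4 benzylated and the benzyl ester cleaved. O-Benzylation gives 14, and hydroxide in DMSO cleaves the hindered ester. No phenoxide is present during the saponification, and the benzyl ether survives. Thus 13 is the single intermediate for both rings.

**13 from 12.** The arene is taken back to its dihydro form, the 3-methoxycyclohexenone 12, by adding two hydrogens across C5–C6. This removes the need to tell two phenols apart, since in 12 one oxygen is an enol ether and the other a ketone. The forward step is a dehydrogenation that must stop at the phenol.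

**12 from 9.** The C3–C4 bond is cut, which opens the ring to the diester 9. Cuts at C1–C6 or C5–C6 would lead to 1,3-dione chemistry with two equivalent enolisable oxygens. The C3–C4 cut leaves the methyl ether on the only ketone-derived carbon of an open chain. The forward reaction is a Claisen closure from the γ-carbon of a β-methoxy enoate onto the remote methyl ester. The ring carboxyl is a benzyl ester from here on, so that 13 emerges ready to be the ring B partner.

**9 from 6 and 7.** The enol ether C–O bond is cut, giving the β-keto ester 6 and trimethyl orthoformate (7). In 6 the acetyl ketone is the only ketone, so O-methylation has no regiochemical choice. The forward step is an acid-catalysed enol ether formation through the ketal 8.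

**6 from 3 and 4.** The C5–C6 bond is cut: the alkylidene acetoacetate 3 takes up the acetate unit of the ketene silyl acetal 4. A base-mediated Michael addition to an octenoate would run on into the unmethylated dione, whereas the silyl nucleophile stops at the open chain through 5. The forward step is a Mukaiyama–Michael addition.

**3 from 1 and 2.** The C1=C6 double bond is cut to hexanal (1) and benzyl acetoacetate (2), both commercial. Hexanal brings C6 and the pentyl chain; the acetoacetate brings C1, C2, C3 and the carboxyl carbon. The forward step is a Knoevenagel condensation.

## Roads not taken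

**Alternative 1: aryne carbomagnesiation and carboxylation.** The cut removes both the pentyl group and the carboxyl group from an intact arene. The aryne from 5-(benzyloxy)-2-iodo-3-methoxyphenyl 4-chlorobenzenesulfonate (A2) would take up a pentyl Grignard reagent at the carbon remote from the methoxy group. The aryl magnesium species, held next to the methoxy group, would then be carboxylated to 4-(benzyloxy)-2-methoxy-6-pentylbenzoic acid (A1), which is the same compound as 15.
- Merits: two bonds form in one flask, the oxygens are already differentiated, and no hindered ester has to be hydrolysed. For the ring A acid this road is shorter than the chosen one.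
- Weak points: A2 needs a phloroglucinol with three different oxygen substituents and an iodination at one defined position between two of them, and desymmetrising phloroglucinol is not selective by itself. The regiochemistry of the addition rests on the inductive pull of one methoxy group. A primary Grignard reagent can also exchange or transfer hydride.
- Comparison: A1 serves only ring A. Ring B needs a free C4–OH and a benzyl ester, so a second series with another oxygen protecting group would be required. The chosen plan is longer to 15 but draws both rings from 13, starts from aliphatic commodity chemicals and has no positional question on an arene.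

**Alternative 2: biomimetic aldol aromatisation on the ring B ester.** The cut is the C1–C6 bond of ring A in an assembled depside. The trioxo ester benzyl 2-methoxy-6-pentyl-4-[(3,5,7-trioxododecanoyl)oxy]benzoate (A4) would close by aldol condensation of chain C2 onto the C7 ketone and aromatise to benzyl 4-[(2,4-dihydroxy-6-pentylbenzoyl)oxy]-2-methoxy-6-pentylbenzoate (A3).
- Merits: the depside ester is made from an unhindered acyl donor, which is better than the hindered coupling of the chosen plan.
- Weak points: A3 has both ring A oxygens free, and the target needs the methyl group on the chelated, less reactive C2–OH. Protection of C4–OH, methylation and deprotection would follow, on a base-sensitive depside. The aryl ester in A4 is an activated ester, so lactonisation of an enol oxygen to a 4-hydroxy-2-pyrone with loss of the ring B phenoxide competes, as does Claisen closure. Ring B must still be made by another route.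
- Comparison: the chosen plan accepts a hindered esterification, but the methyl ether is in place before either ring exists.

**Alternative 3: 2-pyrone plus siloxyalkyne, loss of CO2.** The cut removes C3 and C4 of the arene as an alkyne. The pyrone methyl 2-methoxy-6-oxo-4-pentyl-6H-pyran-3-carboxylate (A6) and triisopropylsilyloxyethyne (A7) would undergo [4+2] cycloaddition, forming C2–C3 and C4–C5. Extrusion of CO2 would then give methyl 2-methoxy-6-pentyl-4-(triisopropylsilyloxy)benzoate (A5).
- Merits: the arene oxidation level is reached without an oxidant, and the C4 oxygen arrives as a silyl ether distinct from the C2 methyl ether. In these two respects this road equals or betters the chosen one.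
- Weak points: A6 is the O-methyl enol form of a glutaconic anhydride, a moisture-sensitive acylating agent that is hard to make with the ester at the required carbon. A7 is a labile reagent needing its own preparation. An electron-rich alkyne and an electron-poor pyrone may react stepwise. A5 is a methyl ester, so ring B would need a hindered saponification and re-esterification.
- Comparison: the chosen plan spends one oxidation step (step 5) but uses commercial starting materials and carries the benzyl ester from the first step.

Key step: step 4

## Route

Remark on the chemistry: the target is achiral. The stereocentres of 5, 6, 8, 9, 10, 11 and 12 are racemic and vanish by step 5, so E/Z and diastereomer mixtures are carried on unseparated. The ring carboxyl is carried as a benzyl ester throughout.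

Step 1
Reactants: 1 hexanal; 2 benzyl acetoacetate (benzyl 3-oxobutanoate)
Product: 3 benzyl 2-acetyloct-2-enoate (E/Z mixture)
Conditions: piperidine (cat.), AcOH (cat.), 4 Å molecular sieves, CH2Cl2, 0 °C
Reagents that add atoms: none
Why: Knoevenagel condensation; iminium activation of the aldehyde and loss of water give the doubly activated alkene, and low temperature with equimolar partners holds back a second Michael addition. The alkene geometry is irrelevant.

Step 2
Reactants: 3 benzyl 2-acetyloct-2-enoate; 4 1-methoxy-1-(trimethylsilyloxy)ethene
Product: 6 1-benzyl 5-methyl 2-acetyl-3-pentylpentanedioate (racemic diastereomer mixture), via trimethylsilyl enol ether 5 (not isolated)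
Conditions: Sc(OTf)3 (10 mol %), CH2Cl2, −78 °C to 0 °C; then 1 M HCl, THF, rt
Reagents that add atoms: none
Why: Mukaiyama–Michael addition; the Lewis acid chelates the 1,3-dicarbonyl unit of 3, the ketene silyl acetal adds to the β-carbon, and silyl transfer gives 5, which dilute acid hydrolyses. The two new stereocentres need no control because both become sp2 later.

Step 3
Reactants: 6 1-benzyl 5-methyl 2-acetyl-3-pentylpentanedioate; 7 trimethyl orthoformate
Product: 9 1-benzyl 5-methyl 2-(1-methoxyethylidene)-3-pentylpentanedioate (racemic E/Z mixture), via dimethyl ketal 8 (not isolated)
Conditions: HC(OMe)3 (neat, excess), conc. H2SO4 (cat.), rt to 40 °C; Et3N quench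
Reagents that add atoms: none
Why: Enol ether formation of a β-keto ester; acid-catalysed ketalisation by the orthoformate and loss of methanol from 8 give the conjugated β-methoxy enoate, and the acetyl ketone is the only carbonyl that can react. Working without added methanol limits acid-catalysed exchange at the benzyl ester.

Step 4
Reactants: 9 1-benzyl 5-methyl 2-(1-methoxyethylidene)-3-pentylpentanedioate
Product: 12 benzyl 2-methoxy-4-oxo-6-pentylcyclohex-2-ene-1-carboxylate (racemic diastereomer mixture), via cyclohex-1-ene keto ester 10 (not isolated), via potassium dienolate 11 (not isolated)
Conditions: KOtBu (2.2 equiv), THF, 0 °C to rt; AcOH quench at 0 °C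
Reagents that add atoms: none
Why: Vinylogous Dieckmann (intramolecular Claisen) condensation through the dienolate of a β-methoxy enoate, the ring-forming counterpart of the classical alkoxide-mediated γ-acylation of β-alkoxycrotonates. KOtBu reversibly removes a proton from the methyl group on the enol ether carbon; the dienolate no longer has the former alkene geometry, so both isomers of 9 converge. The γ-carbon attacks the methyl ester carbonyl in a 6-(enolendo)-exo-trig closure that forms the C3–C4 bond, and the tetrahedral intermediate expels methoxide to give 10. Deprotonation of 10, a doubly vinylogous β-keto ester, to the dienolate 11 is the thermodynamic sink that pulls the reversible enolisations through; protonation at C1 on work-up gives the vinylogous ester 12. No stereocentre is set under control: C6 is carried racemic, C1 is epimerisable, and both become sp2 in step 5. The selectivity needed is site selectivity among the enolisable positions; attack from the α-carbon of the dienolate or from the enolate of the CH2CO2Me group could only close a four-membered ring, so the γ-carbon alone has a productive path. The benzyl ester is a fully substituted, donor-conjugated enoate before closure and part of an enolate afterwards, and KOMe is poorly soluble in THF, which together should limit ester exchange by the liberated methoxide.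

Step 5
Reactants: 12 benzyl 2-methoxy-4-oxo-6-pentylcyclohex-2-ene-1-carboxylate
Product: 13 benzyl 4-hydroxy-2-methoxy-6-pentylbenzoate
Conditions: DDQ (1.2 equiv), 1,4-dioxane, 80 °C
Reagents that add atoms: none
Why: Quinone dehydrogenation of a cyclohexenone to a phenol; the dienol of 12 (enolised through the acidic C1–H) loses hydride from the pentyl-bearing C6 to give a cation stabilised by both oxygens, and loss of a C5 proton gives the arene. The pentyl group is meta to both oxygens, so benzylic oxidation of the product is not favoured.

Step 6
Reactants: 13 benzyl 4-hydroxy-2-methoxy-6-pentylbenzoate (about half of the material; the rest is kept for step 8)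
Product: 14 benzyl 4-(benzyloxy)-2-methoxy-6-pentylbenzoate
Conditions: BnBr, K2CO3, DMF, rt
Reagents that add atoms: benzyl bromide, BrCc1ccccc1
Why: Williamson ether synthesis on an unhindered phenoxide; the hindered benzyl ester is inert to carbonate.

Step 7
Reactants: 14 benzyl 4-(benzyloxy)-2-methoxy-6-pentylbenzoate
Product: 15 4-(benzyloxy)-2-methoxy-6-pentylbenzoic acid
Conditions: KOH (excess), DMSO/H2O (4:1), 90 °C; then cold 1 M HCl
Reagents that add atoms: potassium hydroxide, [K+].[OH-]
Why: Saponification of a di-ortho-substituted benzoate, which needs poorly solvated hydroxide in DMSO; the aryl benzyl ether and the methyl ether are stable to base, and cold acidification avoids decarboxylation of the electron-rich acid.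

Step 8
Reactants: 15 4-(benzyloxy)-2-methoxy-6-pentylbenzoic acid; 13 benzyl 4-hydroxy-2-methoxy-6-pentylbenzoate
Product: 17 benzyl 4-{[4-(benzyloxy)-2-methoxy-6-pentylbenzoyl]oxy}-2-methoxy-6-pentylbenzoate, via mixed trifluoroacetic anhydride 16 (not isolated)
Conditions: (CF3CO)2O (3 equiv), toluene, rt
Reagents that add atoms: none
Why: Esterification through a mixed trifluoroacetic anhydride, the standard depside coupling; the electron-rich hindered acid ionises towards an acylium ion that the phenol of 13 captures, and the benzyl ester of 13 is untouched under these acidic, non-nucleophilic conditions.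

Step 9
Reactants: 17 benzyl 4-{[4-(benzyloxy)-2-methoxy-6-pentylbenzoyl]oxy}-2-methoxy-6-pentylbenzoate
Product: 18 4-O-demethylplanaic acid, 4-[(4-hydroxy-2-methoxy-6-pentylbenzoyl)oxy]-2-methoxy-6-pentylbenzoic acid
Conditions: H2 (1 atm), 10% Pd/C, EtOAc, rt
Reagents that add atoms: none
Why: Catalytic hydrogenolysis cleaves the benzyl ether and the benzyl ester in one neutral operation; the aryl ester of the depside and the methyl ethers are not hydrogenolysed.

## Compound list

1 | hexanal | CCCCCC=O | starting material
2 | benzyl acetoacetate (benzyl 3-oxobutanoate) | CC(=O)CC(=O)OCc1ccccc1 | starting material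
3 | benzyl 2-acetyloct-2-enoate (E/Z mixture) | CCCCCC=C(C(C)=O)C(=O)OCc1ccccc1 | intermediate
4 | 1-methoxy-1-(trimethylsilyloxy)ethene | C=C(OC)O[Si](C)(C)C | starting material
5 | 1-benzyl 5-methyl 3-pentyl-2-[1-(trimethylsilyloxy)ethylidene]pentanedioate (racemic, E/Z mixture) | CCCCCC(CC(=O)OC)C(C(=O)OCc1ccccc1)=C(C)O[Si](C)(C)C | intermediate (not isolated)
6 | 1-benzyl 5-methyl 2-acetyl-3-pentylpentanedioate (racemic, diastereomer mixture) | CCCCCC(CC(=O)OC)C(C(C)=O)C(=O)OCc1ccccc1 | intermediate
7 | trimethyl orthoformate | COC(OC)OC | starting material
8 | 1-benzyl 5-methyl 2-(1,1-dimethoxyethyl)-3-pentylpentanedioate (racemic, diastereomer mixture) | CCCCCC(CC(=O)OC)C(C(C)(OC)OC)C(=O)OCc1ccccc1 | intermediate (not isolated)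
9 | 1-benzyl 5-methyl 2-(1-methoxyethylidene)-3-pentylpentanedioate (racemic, E/Z mixture) | COC(C)=C(C(=O)OCc1ccccc1)C(CCCCC)CC(=O)OC | intermediate
10 | benzyl 2-methoxy-4-oxo-6-pentylcyclohex-1-ene-1-carboxylate (racemic) | CCCCCC1CC(=O)CC(OC)=C1C(=O)OCc1ccccc1 | intermediate (not isolated)
11 | potassium 4-[(benzyloxy)carbonyl]-3-methoxy-5-pentylcyclohexa-1,3-dien-1-olate (racemic) | CCCCCC1CC([O-])=CC(OC)=C1C(=O)OCc1ccccc1.[K+] | intermediate (not isolated)
12 | benzyl 2-methoxy-4-oxo-6-pentylcyclohex-2-ene-1-carboxylate (racemic, diastereomer mixture) | CCCCCC1CC(=O)C=C(OC)C1C(=O)OCc1ccccc1 | intermediate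
13 | benzyl 4-hydroxy-2-methoxy-6-pentylbenzoate | CCCCCc1cc(O)cc(OC)c1C(=O)OCc1ccccc1 | intermediate
14 | benzyl 4-(benzyloxy)-2-methoxy-6-pentylbenzoate | CCCCCc1cc(OCc2ccccc2)cc(OC)c1C(=O)OCc1ccccc1 | intermediate
15 | 4-(benzyloxy)-2-methoxy-6-pentylbenzoic acid | CCCCCc1cc(OCc2ccccc2)cc(OC)c1C(=O)O | intermediate
16 | 4-(benzyloxy)-2-methoxy-6-pentylbenzoic trifluoroacetic anhydride | CCCCCc1cc(OCc2ccccc2)cc(OC)c1C(=O)OC(=O)C(F)(F)F | intermediate (not isolated)
17 | benzyl 4-{[4-(benzyloxy)-2-methoxy-6-pentylbenzoyl]oxy}-2-methoxy-6-pentylbenzoate | CCCCCc1cc(OC(=O)c2c(CCCCC)cc(OCc3ccccc3)cc2OC)cc(OC)c1C(=O)OCc1ccccc1 | intermediate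
18 | 4-O-demethylplanaic acid | CCCCCc1cc(OC(=O)c2c(CCCCC)cc(O)cc2OC)cc(OC)c1C(=O)O | target

## Step count and uncertain steps

Total step count: 9. Longest linear sequence: 9 steps (1 and 2 to 18; compound 13 enters twice, so there is no separate branch).

**Step 4 (key step).**
- What may go wrong: exchange of the benzyl ester by the liberated methoxide before ring closure; non-productive enolisation next to the methyl ester followed by intermolecular condensation; slow γ-deprotonation of the fully substituted enol ether.
- Fallback, from 6 back to 13: the regiochemical advantage is given up and the ring is closed before methylation.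
  - KOtBu in THF at reflux should close the same C3–C4 bond through the dianion of the β-keto ester, a classical Dieckmann route to dihydroresorcinol esters, giving benzyl 2-hydroxy-4-oxo-6-pentylcyclohex-2-ene-1-carboxylate F1.
  - Bromination and dehydrobromination (Br2, DMF, 0 °C then 80 °C) should give benzyl 2,4-dihydroxy-6-pentylbenzoate F2.
  - MOMCl and iPr2NEt should protect the non-chelated C4–OH, giving benzyl 2-hydroxy-4-(methoxymethoxy)-6-pentylbenzoate F3.
  - MeI and K2CO3 in DMF should methylate the chelated C2–OH, giving benzyl 2-methoxy-4-(methoxymethoxy)-6-pentylbenzoate F4.
  - Dilute HCl in THF/water removes the acetal and returns 13.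

**Step 3.**
- What may go wrong: incomplete conversion of the α-branched ketone, stalling at the ketal stage, acid-catalysed exchange of the benzyl ester by the methanol released, and hydrolysis of the enol ether during work-up.
- Fallback, from 6 directly to 9: the acetal-exchange chemistry is replaced by enolate O-alkylation with Cs2CO3 and dimethyl sulfate in DMF. The hindered tertiary enolate carbon and the hard electrophile favour reaction at oxygen. This makes no new compound (F0).

**Step 5.**
- What may go wrong: incomplete hydride abstraction, addition of the electron-rich dienol to DDQ, and further oxidation of the phenol.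
- Fallback, from 12 back to 13: double deprotonation with LiN(iPr)2 (2.2 equiv, THF, −78 °C) and trapping of the more reactive ketone α'-enolate with PhSeBr should give benzyl 2-methoxy-4-oxo-6-pentyl-5-(phenylselanyl)cyclohex-2-ene-1-carboxylate F5. Oxidation with H2O2 and pyridine, then syn elimination of the selenoxide towards C6–H, gives a cross-conjugated dienone that tautomerises to 13.

**Step 8.**
- What may go wrong: slow acyl transfer because of the two ortho substituents, Friedel–Crafts C-acylation of the electron-rich ring of 13 by the acylium ion, and trifluoroacetylation of the phenol.
- Fallback, from 15 back to 17: (COCl)2 with catalytic DMF in CH2Cl2 converts 15 into 4-(benzyloxy)-2-methoxy-6-pentylbenzoyl chloride F6, which is isolated and then treated with 13, Et3N and catalytic 4-(dimethylamino)pyridine in CH2Cl2 to give 17.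

## Further compounds

F1 | step 4 | benzyl 2-hydroxy-4-oxo-6-pentylcyclohex-2-ene-1-carboxylate (racemic) | CCCCCC1CC(=O)C=C(O)C1C(=O)OCc1ccccc1
F2 | step 4 | benzyl 2,4-dihydroxy-6-pentylbenzoate | CCCCCc1cc(O)cc(O)c1C(=O)OCc1ccccc1
F3 | step 4 | benzyl 2-hydroxy-4-(methoxymethoxy)-6-pentylbenzoate | CCCCCc1cc(OCOC)cc(O)c1C(=O)OCc1ccccc1
F4 | step 4 | benzyl 2-methoxy-4-(methoxymethoxy)-6-pentylbenzoate | CCCCCc1cc(OCOC)cc(OC)c1C(=O)OCc1ccccc1
F0 | step 3 | none | none
F5 | step 5 | benzyl 2-methoxy-4-oxo-6-pentyl-5-(phenylselanyl)cyclohex-2-ene-1-carboxylate (racemic, diastereomer mixture) | CCCCCC1C([Se]c2ccccc2)C(=O)C=C(OC)C1C(=O)OCc1ccccc1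
F6 | step 8 | 4-(benzyloxy)-2-methoxy-6-pentylbenzoyl chloride | CCCCCc1cc(OCc2ccccc2)cc(OC)c1C(=O)Cl
A1 | alternative 1 | 4-(benzyloxy)-2-methoxy-6-pentylbenzoic acid | CCCCCc1cc(OCc2ccccc2)cc(OC)c1C(=O)O
A2 | alternative 1 | 5-(benzyloxy)-2-iodo-3-methoxyphenyl 4-chlorobenzenesulfonate | COc1cc(OCc2ccccc2)cc(OS(=O)(=O)c2ccc(Cl)cc2)c1I
A3 | alternative 2 | benzyl 4-[(2,4-dihydroxy-6-pentylbenzoyl)oxy]-2-methoxy-6-pentylbenzoate | CCCCCc1cc(OC(=O)c2c(CCCCC)cc(O)cc2O)cc(OC)c1C(=O)OCc1ccccc1
A4 | alternative 2 | benzyl 2-methoxy-6-pentyl-4-[(3,5,7-trioxododecanoyl)oxy]benzoate | CCCCCC(=O)CC(=O)CC(=O)CC(=O)Oc1cc(CCCCC)c(C(=O)OCc2ccccc2)c(OC)c1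
A5 | alternative 3 | methyl 2-methoxy-6-pentyl-4-(triisopropylsilyloxy)benzoate | CCCCCc1cc(O[Si](C(C)C)(C(C)C)C(C)C)cc(OC)c1C(=O)OC
A6 | alternative 3 | methyl 2-methoxy-6-oxo-4-pentyl-6H-pyran-3-carboxylate | CCCCCC1=CC(=O)OC(OC)=C1C(=O)OC
A7 | alternative 3 | triisopropylsilyloxyethyne | C#CO[Si](C(C)C)(C(C)C)C(C)C
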